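Four vessels take the same charge of starting material and reagent: a plug-flow tube, a slowly fed flask, a closed stirred flask and a continuous stirred tank.

| setting | south-west | north-west | south-east | north-east |
|---|---|---|---|---|
| starting material | 5.0 mM | 5.0 mM (fed, over 1.20 min) | 5.0 mM | 5.0 mM |
| reagent | 6.00 mM | 6.00 mM | 6.00 mM | 6.00 mM |
| time | 1.5 min | 1.5 min | 1.5 min |  |
| remark | plug flow through a tube for 1.5 min, no back-mixing | all but starting material at the start; starting material goes in evenly over 1.20 min, the run ends at 1.5 min | everything together in a closed stirred flask, run for 1.5 min | a single well-mixed tank run continuously and read at steady state, 1.5 min in it on average |

    2 starting material → side product B (k1 = 76.6 L mol⁻¹ s⁻¹)
    starting material + reagent → target (k2 = 21.3 L mol⁻¹ s⁻¹)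
    starting material → side product A (k3 = 0.0850 s⁻¹)
    starting material + target → side product C (k4 = 2.69 L mol⁻¹ s⁻¹)

- in percentages every species weighs as the starting material in it: one side product B or side product C counts as two
- a step written with two of one species runs at k times the square of its concentration and takes two of it each time
- the stated concentrations are those of everything mixed, before any reaction; amounts are the same in each set-up
- the feed brings no volume worth counting
- run time (south-west): 1.5 min

* the set-up with the highest amount of target at the outlet or at the end, in percent of the starting material put in ("none" if the first two lie within 2 percentage points) (south-west / north-west / south-east / north-east / none)
* amount of target at the outlet or at the end, in percent of the starting material put in, south-west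
* amount of target at the outlet or at the end, in percent of the starting material put in, north-west
* amount of target at the outlet or at the end, in percent of the starting material put in, south-east
* amount of target at the outlet or at the end, in percent of the starting material put in, north-east

I turn each constant into a time at the charged amounts. The step to side product B has the shortest first half-life, 0.0218 min, against 0.090 min for the target step and 0.14 min for the step to side product A. The attack of target to give side product C comes well behind at 0.86 min. So when everything meets at once, as in south-west and south-east, side product B leads from the start. A plug in the tube is a closed flask on the move, so those two must give one number.

North-west feeds over 1.20 min, longer than these half-lives, so starting material is used about as it arrives and stays under the charge. The step to side product B, squared in starting material, then loses ground to the two steps that are first order in it.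

Those two share out what escapes. 21.3 L mol⁻¹ s⁻¹ times 6.00 mM over 0.0850 s⁻¹ gives 1.50: this is the split S, the target formed per side product A formed at a given moment, a selectivity factor with no starting material in it. Reagent can only fall, so target takes at most 60.0% of that stream. My reckoning puts south-west and south-east last but stops short of parting north-west from north-east.

The forecast says north-west wins, with 23.4% for south-west, 42.5% for north-west, 23.4% for south-east and 36.3% for north-east, on the ground that “keeping its concentration low favours the target”.

The simulation gives 23.3%, 42.6%, 23.3% and 36.3% in that order, so north-west wins and the forecast holds. In north-west, reagent ends at 63% of its charge, taking S from 1.50 to 0.945, and the target standing at the end over the side product A standing then, 1.17, lies between them. The neighbour with 10 mM of reagent starts at S = 2.50 and ends at 1.76, with the ratio at 2.06. That neighbour gives 58.0% of target, and its side product B stands at 11.0%.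

The numbers belong to no real substance; the result is computed.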